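**Retrosynthetic overview**

- Numbering: C1 (alkene carbon bearing methyl C20) to C14 round the carbocycle through C5(C19)=C6, C9 (bearing C18H2O), C10 (ether CH) and C12 (bearing C15Me2); the tetrahydrofuran is O–C10–C11–C12–C15.
- Feature used: the isolated trisubstituted alkene C1=C2 of the 14-membered carbocycle has its ring arms C14 and C3 cis and no neighbouring function, and C1/C20 is a former methyl ketone. It is therefore made last, by cutting SO2 out of a 15-membered cyclic sulfone C1–SO2–C2 (Ramberg–Bäcklund ring contraction).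
- The sulfone comes from a thiacycle closed by thiolate SN2 at C2 (sulfur put on C1 through the carbinol, the C2 chloride carried from the start). The open chain is joined at C9–C10 by an Evans syn aldol between an imide holding C2–C9, C18 and C19 (C5=C6 by HWE) and the keto aldehyde C10–C14/C1 from (R)-limonene oxide.
- Ring order: tetrahydrofuran (step 7, cobalt-hydride etherification of the isopropenyl group by the C10 hydroxyl), 15-membered thiacycle (step 12), 14-membered carbocycle (step 14). Then desilylation, allylic oxidation at C19 and malonylation at C18.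

Key step: step 14

Remark: C1 is carried as a mixture of epimers from step 8 to step 13 (left unspecified in those SMILES) because it becomes trigonal in step 14; commercial (+)-limonene oxide (from (R)-limonene, cis/trans mixture) is taken as the chiral starting material.

**Route**

Step 1
Reactants: 1 (4R)-limonene 1,2-oxide (cis/trans mixture)
Product: 2 (3R)-6-oxo-3-(prop-1-en-2-yl)heptanal
Conditions: H5IO6, THF/H2O, 0 °C → rt
Reagents that add atoms: water, O
Why: Hydrolytic opening of the epoxide and periodate glycol cleavage in one flask should give the keto aldehyde; the isopropenyl group and the C12 stereocentre (from limonene) are untouched, and 2 is used at once because it is prone to intramolecular aldol reaction.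

Step 2
Reactants: 3 triethyl phosphonoacetate; 4 1-bromo-3-chloropropane
Product: 5 ethyl 5-chloro-2-(diethoxyphosphoryl)pentanoate (racemic)
Conditions: NaH, THF/DMSO, 0 °C; then 4 (excess), rt → 50 °C
Reagents that add atoms: none
Why: SN2 alkylation of the sodium phosphonoacetate at the C–Br end (bromide leaves far faster than chloride); excess dihalide suppresses dialkylation and cyclobutane formation.

Step 3
Reactants: 6 hex-5-enoic acid; 7 (S)-4-benzyl-2-oxazolidinone
Product: 9 (S)-4-benzyl-3-(hex-5-enoyl)oxazolidin-2-one, via hex-5-enoic pivalic anhydride 8 (not isolated)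
Conditions: PivCl, Et3N, THF, −20 °C; then 7, LiCl, rt
Reagents that add atoms: none
Why: Mixed-anhydride N-acylation of the oxazolidinone; the nucleophile attacks the unhindered hexenoyl carbonyl of the pivalic anhydride.

Step 4
Reactants: 9 (S)-4-benzyl-3-(hex-5-enoyl)oxazolidin-2-one
Product: 11 (S)-4-benzyl-3-(5-oxopentanoyl)oxazolidin-2-one, via ozonide 10 (not isolated)
Conditions: O3, CH2Cl2, −78 °C; then PPh3, −78 °C → rt
Reagents that add atoms: ozone, [O-][O+]=O
Why: Ozonolysis with reductive work-up cleaves the only alkene to the C6 aldehyde; the imide is inert.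

Step 5
Reactants: 11 (S)-4-benzyl-3-(5-oxopentanoyl)oxazolidin-2-one; 5 ethyl 5-chloro-2-(diethoxyphosphoryl)pentanoate
Product: 12 ethyl (E)-7-[(S)-4-benzyl-2-oxooxazolidin-3-yl]-2-(3-chloropropyl)-7-oxohept-2-enoate
Conditions: LiCl, DBU, MeCN, 0 °C → rt
Reagents that add atoms: none
Why: Horner–Wadsworth–Emmons olefination under Masamune–Roush conditions, which the imide tolerates; it should favour the E enoate (ester trans to C7, so C4 and C7 are cis as in the target), and the minor Z isomer is removed by chromatography.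

Step 6
Reactants: 12 ethyl (E)-7-[(S)-4-benzyl-2-oxooxazolidin-3-yl]-2-(3-chloropropyl)-7-oxohept-2-enoate; 2 (3R)-6-oxo-3-(prop-1-en-2-yl)heptanal
Product: 14 ethyl (2E,6S,7R,9R)-6-[(S)-4-benzyl-2-oxooxazolidine-3-carbonyl]-2-(3-chloropropyl)-7-hydroxy-12-oxo-9-(prop-1-en-2-yl)tridec-2-enoate, via dibutylboron Z-enolate 13 (not isolated)
Conditions: Bu2BOTf (1.05 equiv), iPr2NEt, CH2Cl2, −78 → 0 °C; then 2, −78 → −20 °C; pH 7 buffer, MeOH, H2O2, 0 °C
Reagents that add atoms: none
Why: Evans syn aldol: the Z(O)-boron enolate reacts through a closed Zimmerman–Traxler chair on the face away from the benzyl group, which sets C9 and C10 (the syn pair that becomes 9R,10R in the target) under auxiliary control. At −78 °C the aldehyde reacts in preference to the methyl ketone, and the enoate cannot be enolized.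

Step 7
Reactants: 14 syn-aldol adduct
Product: 15 ethyl (2E,6S)-6-[(S)-4-benzyl-2-oxooxazolidine-3-carbonyl]-2-(3-chloropropyl)-6-[(2R,4R)-5,5-dimethyl-4-(3-oxobutyl)oxolan-2-yl]hex-2-enoate
Conditions: Co(salen) catalyst C36H52CoN2O2 (divalent cobalt; N,N′-bis(3,5-di-tert-butylsalicylidene)-1,2-cyclohexanediamine ligand, cat.), N-fluoro-2,4,6-trimethylpyridinium triflate, PhSiH3, PhCF3, rt
Reagents that add atoms: none
Why: Cobalt-hydride hydrogen-atom transfer with radical-polar crossover (hydroalkoxylation of an unactivated alkene): H adds to the terminal CH2 of the 1,1-disubstituted alkene, and the oxidized tertiary C15 centre is captured 5-exo by the C10 hydroxyl. The hindered, electron-poor trisubstituted enoate is a much poorer H-atom acceptor, the ketone oxygen is a weaker nucleophile than the hydroxyl, and no stereocentre is formed because C15 carries two methyls.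

Step 8
Reactants: 15 tetrahydrofuran imide
Product: 16 ethyl (2E,6R)-2-(3-chloropropyl)-7-hydroxy-6-[(2R,4R)-4-(3-hydroxybutyl)-5,5-dimethyloxolan-2-yl]hept-2-enoate (carbinol epimers)
Conditions: LiBH4, MeOH (1 equiv), Et2O, 0 °C
Reagents that add atoms: none
Why: LiBH4 cleaves the N-acyl oxazolidinone reductively to the C18 alcohol and reduces the ketone (C1 carbinol unselectively, which is of no consequence). The primary chloride is inert, and any early reduction of the enoate converges in step 9.

Step 9
Reactants: 16 hydroxy ester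
Product: 17 (2E,6R)-2-(3-chloropropyl)-6-[(2R,4R)-4-(3-hydroxybutyl)-5,5-dimethyloxolan-2-yl]hept-2-ene-1,7-diol (carbinol epimers)
Conditions: DIBAL-H (iBu2AlH, excess), CH2Cl2, −78 → 0 °C; aq. potassium sodium tartrate
Reagents that add atoms: none
Why: DIBAL-H 1,2-reduction of the α,β-unsaturated ester gives the C19 allylic alcohol without touching the alkene geometry or the alkyl chloride.

Step 10
Reactants: 17 triol
Product: 18 1,7-bis-O-TBS ether of 17 (C18 and C19 silylated; C1 carbinol free)
Conditions: TBSCl (2.2 equiv), imidazole, CH2Cl2, 0 °C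
Reagents that add atoms: tert-butyldimethylsilyl chloride (TBSCl), CC(C)(C)[Si](C)(C)Cl
Why: The two primary hydroxyls are silylated in preference to the secondary C1 carbinol on steric grounds.

Step 11
Reactants: 18 bis-TBS chloro alcohol
Product: 19 C1 thioacetate of 18 (AcS in place of the secondary OH)
Conditions: PPh3, DIAD, AcSH, THF, 0 °C → rt
Reagents that add atoms: thioacetic acid, CC(=O)S
Why: Mitsunobu displacement of the secondary alcohol by thioacetate with inversion (both epimers react); the neutral conditions leave the primary chloride and the silyl ethers alone.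

Step 12
Reactants: 19 C1 thioacetate
Product: 21 15-membered cyclic sulfide C1–S–C2 (bis-TBS; C1 epimers), via caesium thiolate 20 (not isolated)
Conditions: Cs2CO3, MeOH, NaI (cat.), degassed DMF, 50 °C, syringe-pump addition (high dilution)
Reagents that add atoms: none
Why: Methanolysis of the thioacetate frees the caesium thiolate, which closes the 15-membered ring by exo-tet SN2 at the primary carbon C2 (iodide exchange speeds up the chloride). Caesium thiolates in DMF under high dilution are the standard for macrocyclic sulfides, and oxygen is excluded to avoid disulfide.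

Step 13
Reactants: 21 cyclic sulfide
Product: 22 15-membered cyclic sulfone C1–SO2–C2 (bis-TBS; C1 epimers)
Conditions: (NH4)6Mo7O24·4H2O (cat.), 30% H2O2, EtOH, 0 °C → rt
Reagents that add atoms: hydrogen peroxide, OO
Why: Molybdate-catalysed peroxide oxidation takes sulfide to sulfone; the peroxomolybdate reacts at sulfur and should not epoxidize the trisubstituted alkene at this temperature.

Step 14
Reactants: 22 15-membered cyclic sulfone
Product: 25 bis-TBS (1Z,5E)-diene of the 14-membered carbocycle, via C2-bromo sulfone 23 (not isolated), via cis-fused episulfone 24 (not isolated)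
Conditions: KOH/Al2O3, CBr2F2, t-BuOH/CH2Cl2, 0 °C → rt
Reagents that add atoms: none
Why: Ramberg–Bäcklund reaction with in situ halogenation: hydroxide on alumina forms the α-sulfonyl carbanion, which takes bromine from CBr2F2 (at C2 as drawn; bromination at C1 converges), a second deprotonation at the other α-carbon closes the thiirane 1,1-dioxide 24 by 1,3-displacement, and cheletropic loss of SO2 leaves C1=C2. The closest known reactions are ring contractions of macrocyclic sulfones to cycloalkenes and Ramberg–Bäcklund syntheses of trisubstituted alkenes from secondary-alkyl primary-alkyl sulfones. The 14-membered carbocycle is closed by 3-exo-tet formation of the C1–C2 bond inside the 15-membered thiacycle, followed by stereospecific SO2 extrusion. No stereocentre is formed, and both C1 epimers of 22 converge because C1 becomes a carbanion (or the bromide-bearing carbon) and then trigonal. The step needs the Z alkene (ring arms C14 and C3 cis), hence the cis-fused episulfone; this is the kinetically favoured closure under weak-base conditions that do not epimerize the episulfone at C2, but nothing in the substrate enforces it and the macrocycle may override it, so the geometry has to be checked here. The silyl ethers, the tetrahydrofuran and the C5=C6 alkene tolerate KOH/Al2O3, and the bromofluoromethane releases CF2 rather than a more reactive dihalocarbene.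

Step 15
Reactants: 25 bis-TBS diene
Product: 26 (1Z,5E)-diene-18,19-diol
Conditions: TBAF, THF, 0 °C → rt
Reagents that add atoms: none
Why: Fluoride cleaves both primary TBS ethers; nothing else in the molecule is fluoride- or base-sensitive.

Step 16
Reactants: 26 diene diol
Product: 27 (1Z,5E)-18-hydroxy-dien-19-al (hydroxy enal)
Conditions: MnO2 (activated, excess), CH2Cl2, rt
Reagents that add atoms: none
Why: MnO2 oxidizes only the allylic C19 alcohol and leaves the saturated C18 alcohol; the E enal (CHO trans to C7) is retained and is the thermodynamically preferred geometry.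

Step 17
Reactants: 28 Meldrum's acid; 29 allyl alcohol
Product: 30 allyl hydrogen malonate
Conditions: toluene, 100 °C
Reagents that add atoms: none
Why: Thermal alcoholysis of Meldrum's acid: ring opening by the alcohol and loss of acetone give the malonic half ester.

Step 18
Reactants: 27 hydroxy enal; 30 allyl hydrogen malonate
Product: 31 C18 allyl malonate of 27
Conditions: EDC·HCl, DMAP (cat.), CH2Cl2, 0 °C → rt
Reagents that add atoms: none
Why: Carbodiimide (Steglich) esterification of the primary C18 alcohol; fast acylation at 0 °C should precede any oxa-Michael addition to the hindered α-substituted enal.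

Step 19
Reactants: 31 C18 allyl malonate
Product: 32 CNP0170412.1 (target)
Conditions: Pd(PPh3)4 (cat., zerovalent palladium), N-methylaniline, THF, rt; pH 4 buffer work-up
Reagents that add atoms: none
Why: Tsuji–Trost deallylation: palladium ionizes the allyl ester and N-methylaniline traps the π-allyl complex; a weakly nucleophilic aniline is chosen so that the enal is spared, and neither acid nor strong base touches the dienes.

**Compound list**

1 | (4R)-limonene 1,2-oxide, cis/trans mixture | CC12OC1C[C@@H](CC2)C(C)=C | starting material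
2 | (3R)-6-oxo-3-(prop-1-en-2-yl)heptanal | O=CC[C@@H](CCC(C)=O)C(C)=C | intermediate
3 | triethyl phosphonoacetate | CCOC(=O)CP(=O)(OCC)OCC | starting material
4 | 1-bromo-3-chloropropane | ClCCCBr | starting material
5 | ethyl 5-chloro-2-(diethoxyphosphoryl)pentanoate (racemic) | CCOC(=O)C(CCCCl)P(=O)(OCC)OCC | intermediate
6 | hex-5-enoic acid | C=CCCCC(=O)O | starting material
7 | (S)-4-benzyl-2-oxazolidinone | O=C1N[C@@H](Cc2ccccc2)CO1 | starting material
8 | hex-5-enoic pivalic anhydride (not isolated) | C=CCCCC(=O)OC(=O)C(C)(C)C | intermediate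
9 | (S)-4-benzyl-3-(hex-5-enoyl)oxazolidin-2-one | C=CCCCC(=O)N1[C@@H](Cc2ccccc2)COC1=O | intermediate
10 | ozonide of 9, (S)-4-benzyl-3-[4-(1,2,4-trioxolan-3-yl)butanoyl]oxazolidin-2-one (not isolated) | O=C(CCCC1OCOO1)N2[C@@H](Cc3ccccc3)COC2=O | intermediate
11 | (S)-4-benzyl-3-(5-oxopentanoyl)oxazolidin-2-one | O=CCCCC(=O)N1[C@@H](Cc2ccccc2)COC1=O | intermediate
12 | ethyl (E)-7-[(S)-4-benzyl-2-oxooxazolidin-3-yl]-2-(3-chloropropyl)-7-oxohept-2-enoate | CCOC(=O)/C(CCCCl)=C/CCCC(=O)N1[C@@H](Cc2ccccc2)COC1=O | intermediate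
13 | dibutylboron Z(O)-enolate of 12 (not isolated) | CCCCB(CCCC)O/C(=C\CC/C=C(\CCCCl)C(=O)OCC)N1[C@@H](Cc2ccccc2)COC1=O | intermediate
14 | ethyl (2E,6S,7R,9R)-6-[(S)-4-benzyl-2-oxooxazolidine-3-carbonyl]-2-(3-chloropropyl)-7-hydroxy-12-oxo-9-(prop-1-en-2-yl)tridec-2-enoate | ClCCC/C(C(=O)OCC)=C\CC[C@H](C(=O)N1[C@@H](Cc2ccccc2)COC1=O)[C@H](O)C[C@@H](CCC(C)=O)C(C)=C | intermediate
15 | ethyl (2E,6S)-6-[(S)-4-benzyl-2-oxooxazolidine-3-carbonyl]-2-(3-chloropropyl)-6-[(2R,4R)-5,5-dimethyl-4-(3-oxobutyl)oxolan-2-yl]hex-2-enoate | ClCCC/C(C(=O)OCC)=C\CC[C@H](C(=O)N1[C@@H](Cc2ccccc2)COC1=O)[C@H]3C[C@@H](CCC(C)=O)C(C)(C)O3 | intermediate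
16 | ethyl (2E,6R)-2-(3-chloropropyl)-7-hydroxy-6-[(2R,4R)-4-(3-hydroxybutyl)-5,5-dimethyloxolan-2-yl]hept-2-enoate, carbinol epimers | ClCCC/C(C(=O)OCC)=C\CC[C@H](CO)[C@H]1C[C@@H](CCC(C)O)C(C)(C)O1 | intermediate
17 | (2E,6R)-2-(3-chloropropyl)-6-[(2R,4R)-4-(3-hydroxybutyl)-5,5-dimethyloxolan-2-yl]hept-2-ene-1,7-diol, carbinol epimers | ClCCC/C(CO)=C\CC[C@H](CO)[C@H]1C[C@@H](CCC(C)O)C(C)(C)O1 | intermediate
18 | 1,7-bis-O-TBS ether of 17 (C18 and C19 OTBS, C1 carbinol free) | ClCCC/C(CO[Si](C)(C)C(C)(C)C)=C\CC[C@H](CO[Si](C)(C)C(C)(C)C)[C@H]1C[C@@H](CCC(C)O)C(C)(C)O1 | intermediate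
19 | C1 thioacetate of 18 | ClCCC/C(CO[Si](C)(C)C(C)(C)C)=C\CC[C@H](CO[Si](C)(C)C(C)(C)C)[C@H]1C[C@@H](CCC(C)SC(C)=O)C(C)(C)O1 | intermediate
20 | caesium C1 thiolate from 19 (not isolated) | [Cs+].ClCCC/C(CO[Si](C)(C)C(C)(C)C)=C\CC[C@H](CO[Si](C)(C)C(C)(C)C)[C@H]1C[C@@H](CCC(C)[S-])C(C)(C)O1 | intermediate
21 | 15-membered cyclic sulfide (S between C1 and C2; (5E,9R,10R,12R); C18, C19 OTBS; C10–O–C15 tetrahydrofuran; C1 epimers) | CC1SCCC/C(CO[Si](C)(C)C(C)(C)C)=C\CC[C@H](CO[Si](C)(C)C(C)(C)C)[C@H]2C[C@@H](CC1)C(C)(C)O2 | intermediate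
22 | 15-membered cyclic sulfone of 21 (C1 epimers) | CC1S(=O)(=O)CCC/C(CO[Si](C)(C)C(C)(C)C)=C\CC[C@H](CO[Si](C)(C)C(C)(C)C)[C@H]2C[C@@H](CC1)C(C)(C)O2 | intermediate
23 | C2-bromo sulfone of 22 (not isolated) | CC1S(=O)(=O)C(Br)CC/C(CO[Si](C)(C)C(C)(C)C)=C\CC[C@H](CO[Si](C)(C)C(C)(C)C)[C@H]2C[C@@H](CC1)C(C)(C)O2 | intermediate
24 | cis-fused episulfone (thiirane 1,1-dioxide across C1–C2, C14 and C3 cis; one face drawn; not isolated) | C[C@]12S(=O)(=O)[C@H]1CC/C(CO[Si](C)(C)C(C)(C)C)=C\CC[C@H](CO[Si](C)(C)C(C)(C)C)[C@H]3C[C@@H](CC2)C(C)(C)O3 | intermediate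
25 | bis-TBS (1Z,5E,9R,10R,12R)-diene: 14-membered carbocycle, C18 and C19 CH2OTBS, C10–O–C15 tetrahydrofuran bridge | C/C1=C/CC/C(CO[Si](C)(C)C(C)(C)C)=C\CC[C@H](CO[Si](C)(C)C(C)(C)C)[C@H]2C[C@@H](CC1)C(C)(C)O2 | intermediate
26 | (1Z,5E)-diene-18,19-diol | C/C1=C/CC/C(CO)=C\CC[C@H](CO)[C@H]2C[C@@H](CC1)C(C)(C)O2 | intermediate
27 | (1Z,5E)-18-hydroxy-dien-19-al | C/C1=C/CC/C(C=O)=C\CC[C@H](CO)[C@H]2C[C@@H](CC1)C(C)(C)O2 | intermediate
28 | Meldrum's acid (2,2-dimethyl-1,3-dioxane-4,6-dione) | CC1(C)OC(=O)CC(=O)O1 | starting material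
29 | allyl alcohol | C=CCO | starting material
30 | allyl hydrogen malonate | C=CCOC(=O)CC(=O)O | intermediate
31 | C18 allyl malonate of 27 | C/C1=C/CC/C(C=O)=C\CC[C@H](COC(=O)CC(=O)OCC=C)[C@H]2C[C@@H](CC1)C(C)(C)O2 | intermediate
32 | CNP0170412.1 | C/C1=C/CC/C(C=O)=C\CC[C@H](COC(=O)CC(=O)O)[C@H]2C[C@@H](CC1)C(C)(C)O2 | target

**Step count**

Total: 19 steps. Longest linear sequence: 16 steps (steps 3–16, 18 and 19, from hex-5-enoic acid 6).

**Steps most likely to fail**

1. Step 14. Closure of the episulfone with the ring arms trans, or a second bromination at C2 before closure, would erode the Z geometry that the target needs. The fallback is a stereospecific olefin inversion. It sets out from sulfone 22: if the contraction runs through the trans-fused episulfone F1, the (1E)-diene F2 results. F2 is epoxidized at the more electron-rich C1=C2 alkene, which carries no allylic oxygen (mCPBA, NaHCO3, CH2Cl2, −20 °C), to the trans-epoxide F3. Ph2PLi (THF, rt) opens F3 at C2 with inversion to the lithium alkoxide phosphine F4. MeI then quaternizes phosphorus to the betaine F5, which loses methyldiphenylphosphine oxide by syn elimination and gives the Z alkene, coming back to the route at 25.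

2. Step 12. Intermolecular S-alkylation and oxidative coupling of the hindered secondary thiolate may outrun the slow displacement of chloride. The fallback closes the ring at the other carbon–sulfur bond. It sets out from 18: potassium thioacetate (KSAc, NaI cat., DMF, 40 °C) displaces the primary chloride to give the C2 thioacetate F6 with the C1 carbinol free, and MsCl/Et3N gives the C1 mesylate F7. Cs2CO3/MeOH in degassed DMF under high dilution frees the unhindered primary caesium thiolate F8, which displaces the C1 mesylate (SN2 with inversion; the C1 configuration is irrelevant) and comes back at 21.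

3. Step 7. Hydrogen-atom transfer to the enoate, or capture of the C15 cation by the C1 carbonyl oxygen, would mean insufficient chemoselectivity in the etherification. The fallback uses electrophilic instead of radical activation. It sets out from 14: I2/NaHCO3 in MeCN at 0 °C effects 5-exo iodoetherification of the electron-rich 1,1-disubstituted alkene only (the enoate is inert to electrophilic iodine), giving the iodomethyl tetrahydrofuran F9 (C15 epimers). Bu3SnH/AIBN (toluene, 80 °C) removes the iodine by radical reduction, which also erases the C15 stereocentre, and comes back at 15.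

**Further compounds**

F1 | step 14 | trans-fused episulfone (C14 and C3 trans; one face drawn; not isolated) | C[C@]12S(=O)(=O)[C@@H]1CC/C(CO[Si](C)(C)C(C)(C)C)=C\CC[C@H](CO[Si](C)(C)C(C)(C)C)[C@H]3C[C@@H](CC2)C(C)(C)O3
F2 | step 14 | (1E)-isomer of 25 | C/C1=C\CC/C(CO[Si](C)(C)C(C)(C)C)=C\CC[C@H](CO[Si](C)(C)C(C)(C)C)[C@H]2C[C@@H](CC1)C(C)(C)O2
F3 | step 14 | trans-1,2-epoxide of F2 (one face drawn) | C[C@]12O[C@@H]1CC/C(CO[Si](C)(C)C(C)(C)C)=C\CC[C@H](CO[Si](C)(C)C(C)(C)C)[C@H]3C[C@@H](CC2)C(C)(C)O3
F4 | step 14 | lithium C1 alkoxide with C2 diphenylphosphanyl group (not isolated) | [Li+].C[C@]1([O-])[C@@H](P(c2ccccc2)c3ccccc3)CC/C(CO[Si](C)(C)C(C)(C)C)=C\CC[C@H](CO[Si](C)(C)C(C)(C)C)[C@H]4C[C@@H](CC1)C(C)(C)O4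
F5 | step 14 | methyldiphenylphosphonium betaine (not isolated) | C[C@]1([O-])[C@@H]([P+](C)(c2ccccc2)c3ccccc3)CC/C(CO[Si](C)(C)C(C)(C)C)=C\CC[C@H](CO[Si](C)(C)C(C)(C)C)[C@H]4C[C@@H](CC1)C(C)(C)O4
F6 | step 12 | C2 thioacetate with free C1 carbinol | CC(=O)SCCC/C(CO[Si](C)(C)C(C)(C)C)=C\CC[C@H](CO[Si](C)(C)C(C)(C)C)[C@H]1C[C@@H](CCC(C)O)C(C)(C)O1
F7 | step 12 | C1 mesylate of F6 | CC(=O)SCCC/C(CO[Si](C)(C)C(C)(C)C)=C\CC[C@H](CO[Si](C)(C)C(C)(C)C)[C@H]1C[C@@H](CCC(C)OS(C)(=O)=O)C(C)(C)O1
F8 | step 12 | primary caesium thiolate with C1 mesylate (not isolated) | [Cs+].[S-]CCC/C(CO[Si](C)(C)C(C)(C)C)=C\CC[C@H](CO[Si](C)(C)C(C)(C)C)[C@H]1C[C@@H](CCC(C)OS(C)(=O)=O)C(C)(C)O1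
F9 | step 7 | iodomethyl tetrahydrofuran from 14 (C15 epimers) | ClCCC/C(C(=O)OCC)=C\CC[C@H](C(=O)N1[C@@H](Cc2ccccc2)COC1=O)[C@H]3C[C@@H](CCC(C)=O)C(C)(CI)O3
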